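**Assumption:** atom labels C1–C15 follow guaianolide numbering. The alkoxymethylstannane, Bredereck's reagent, the silyl chlorides and Ac2O are treated as reagents; every skeleton fragment is a numbered starting material. The ester side chain is (R)-2-methylbutanoate, as written in the SMILES.

**Retrosynthetic overview**
1. Target ⇐ its C15 p-methoxybenzyl ether (last step: oxidative ether cleavage).
2. Seven-membered ring, trans-lactone and exocyclic methylene ⇐ one reductive ketyl radical cyclization of a C6 aldehyde onto a 2-(acetoxymethyl)enoate (C6–C7 bond), then β-elimination and lactonization in the same flask.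
3. Enoate side chain ⇐ bicyclic enal by syn-selective α-acyloxyallylation (C8–C9, brings in the 2-methylbutanoate) and cross metathesis (C7=C11).
4. Bridged enol ether (2-oxabicyclo[3.2.1]octene) ⇐ cis hydroxy aldehyde by formylation and cyclocondensation (O–C14); the all-cis cyclopentane ⇐ 3-allylcyclopentenone by CBS reduction, silicon-tethered radical cyclization (C5–C6) and ketone alkoxymethylation (C4).
5. Ring order: cyclopentane (bought) → bridged dihydropyran → cycloheptane and γ-lactone together.

**Route**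

Step 1
Reactants: 1 3-methoxycyclopent-2-en-1-one; 2 allylmagnesium bromide
Product: 3 3-(prop-2-en-1-yl)cyclopent-2-en-1-one
Conditions: THF, −78 to 0 °C; then 1 M HCl, 0 °C
Reagents that add atoms: water, O
Why: Stork–Danheiser sequence: 1,2-addition of the Grignard reagent to the vinylogous ester, then acid hydrolysis and β-elimination, transposes the carbonyl and gives the 3-substituted enone (no stereocentre).

Step 2
Reactants: 3 3-(prop-2-en-1-yl)cyclopent-2-en-1-one
Product: 4 (1S)-3-(prop-2-en-1-yl)cyclopent-2-en-1-ol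
Conditions: (R)-2-methyl-CBS-oxazaborolidine (20 mol%), catecholborane, toluene, −78 °C; aq. NaOH work-up
Reagents that add atoms: none
Why: Corey–Bakshi–Shibata reduction: the ring alkene acts as the large group, so the (R)-catalyst gives the (S)-allylic alcohol, and catecholborane at −78 °C does not hydroborate the terminal alkene.

Step 3
Reactants: 4 (1S)-3-(prop-2-en-1-yl)cyclopent-2-en-1-ol; 5 (bromomethyl)chlorodimethylsilane
Product: 8 (1S,2S,3S)-2-(hydroxymethyl)-3-(prop-2-en-1-yl)cyclopentan-1-ol (OH, CH2OH and allyl all cis), via bromomethylsilyl ether 6 (not isolated), via bicyclic siloxane 7 (not isolated)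
Conditions: Et3N, DMAP (cat.), PhH, rt; then Bu3SnH (slow addition), AIBN, PhH (0.02 M), 80 °C; then KF, KHCO3, 30% H2O2, THF–MeOH, rt
Reagents that add atoms: hydrogen peroxide, OO
Why: Stork–Nishiyama silicon-tethered radical cyclization with Tamao–Fleming oxidation: the α-silyl radical adds 5-exo-trig to the ring CH= carbon on the face of the tethering oxygen (sets C5), Bu3SnH quenches the tertiary radical from the convex face anti to the new ring (sets C1, allyl cis), and C–Si becomes C–OH with retention.

Step 4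
Reactants: 8 (1S,2S,3S)-2-(hydroxymethyl)-3-(prop-2-en-1-yl)cyclopentan-1-ol
Product: 9 (1S,2S,3S)-2-[(tert-butyldimethylsilyloxy)methyl]-3-(prop-2-en-1-yl)cyclopentan-1-ol
Conditions: TBSCl (1.05 equiv), imidazole, CH2Cl2, −20 °C
Reagents that add atoms: tert-butyldimethylsilyl chloride, CC(C)(C)[Si](C)(C)Cl
Why: Selective silylation of the primary over the secondary hydroxyl on steric grounds.

Step 5
Reactants: 9 (1S,2S,3S)-2-[(tert-butyldimethylsilyloxy)methyl]-3-(prop-2-en-1-yl)cyclopentan-1-ol
Product: 10 (2S,3S)-2-[(tert-butyldimethylsilyloxy)methyl]-3-(prop-2-en-1-yl)cyclopentan-1-one (cis)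
Conditions: Dess–Martin periodinane, NaHCO3, CH2Cl2, 0 °C; used at once
Reagents that add atoms: none
Why: Buffered Dess–Martin oxidation gives the ketone without epimerising the adjacent cis stereocentre.

Step 6
Reactants: 10 (2S,3S)-2-[(tert-butyldimethylsilyloxy)methyl]-3-(prop-2-en-1-yl)cyclopentan-1-one
Product: 11 (1S,2S,3S)-1-[(4-methoxybenzyloxy)methyl]-2-[(tert-butyldimethylsilyloxy)methyl]-3-(prop-2-en-1-yl)cyclopentan-1-ol (tertiary OH cis to both ring substituents)
Conditions: PMBOCH2SnBu3, n-BuLi, THF, −78 °C; CeCl3; then 10, −78 °C; aq. NH4Cl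
Reagents that add atoms: tributyl[(4-methoxybenzyloxy)methyl]stannane, CCCC[Sn](CCCC)(CCCC)COCc1ccc(OC)cc1
Why: Still alkoxymethyl-lithium 1,2-addition (as the less basic organocerium): the nucleophile enters anti to the two cis ring substituents, so the new tertiary hydroxyl is cis to both (sets C4).

Step 7
Reactants: 11 (1S,2S,3S)-1-[(4-methoxybenzyloxy)methyl]-2-[(tert-butyldimethylsilyloxy)methyl]-3-(prop-2-en-1-yl)cyclopentan-1-ol
Product: 12 the corresponding cyclopentylacetaldehyde (allyl cut to CH2CHO; in equilibrium with its bridged lactol)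
Conditions: OsO4 (2 mol%), NaIO4, 2,6-lutidine, dioxane–H2O, rt
Reagents that add atoms: sodium periodate, [Na+].[O-]I(=O)(=O)=O; water, O
Why: Lemieux–Johnson oxidative cleavage of the only alkene; no stereocentre is touched.

Step 8
Reactants: 12 the cyclopentylacetaldehyde
Product: 14 1-[(4-methoxybenzyloxy)methyl]-8-[(tert-butyldimethylsilyloxy)methyl]-2-oxabicyclo[3.2.1]oct-3-ene-4-carbaldehyde (C8 substituent on the side of the enol ether bridge), via enaminal 13 (not isolated)
Conditions: t-BuOCH(NMe2)2, PhMe, 80 °C; then AcOH (5 equiv), PhMe, 60 °C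
Reagents that add atoms: tert-butoxybis(dimethylamino)methane (Bredereck's reagent), CC(C)(C)OC(N(C)C)N(C)C
Why: Aminomethylenation of the aldehyde α-CH2, then acid-promoted intramolecular addition–elimination by the cis tertiary hydroxyl, expels dimethylamine and closes the bridged enol ether (O–C14); no new stereocentre, the cis geometry from steps 3 and 6 makes closure possible.

Step 9
Reactants: 15 (R)-2-methylbutanoic acid; 16 acrolein
Product: 18 3-chloroprop-1-en-1-yl (R)-2-methylbutanoate (E/Z mixture; both isomers converge in step 10), via acid chloride 17 (not isolated)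
Conditions: (COCl)2, DMF (cat.), CH2Cl2, 0 °C to rt; then 16, ZnCl2 (5 mol%), −20 to 0 °C
Reagents that add atoms: oxalyl chloride, ClC(=O)C(Cl)=O
Why: Acid chloride formation and Lewis-acid-catalysed 1,4-addition of the acyl chloride to acrolein; base-free conditions leave the α-stereocentre intact.

Step 10
Reactants: 14 the bicyclic enal; 18 3-chloroprop-1-en-1-yl (R)-2-methylbutanoate
Product: 20 syn (threo) adduct with C9–OH, C8–O-(R)-2-methylbutanoyl and a C7 vinyl group on the bicyclic core, via trimethylsilyl ether 19 (not isolated)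
Conditions: CrCl3 (10 mol%), (R,R)-N,N′-bis(3,5-di-tert-butylsalicylidene)-1,2-cyclohexanediamine (12 mol%; antipode to be confirmed on the first run), Mn powder, Et3N (20 mol%), Me3SiCl, MeCN, rt; then NH4F, MeOH, 0 °C
Reagents that add atoms: chlorotrimethylsilane, C[Si](C)(C)Cl (silyl group present in 19 only)
Why: Catalytic asymmetric Nozaki–Hiyama–Kishi α-acyloxyallylation: the γ-acyloxyallylchromium adds through its oxygen-bearing carbon in a closed transition state to give the syn 1,2-diol monoester, and the salen ligand selects the aldehyde face (sets C8 and C9).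

Step 11
Reactants: 20 the syn adduct; 21 methyl 2-(hydroxymethyl)acrylate
Product: 22 (E)-enoate with C7=C11, C13–OH and C9–OH (C8 trans to CO2Me)
Conditions: second-generation Hoveyda–Grubbs catalyst (10 mol%), 21 (5 equiv), CH2Cl2, 40 °C
Reagents that add atoms: none
Why: Olefin cross metathesis of the terminal alkene with the 1,1-disubstituted acrylate, driven by loss of ethene and giving the thermodynamically preferred (E) trisubstituted enoate.

Step 12
Reactants: 22 the (E)-enoate diol
Product: 23 diacetate (C9–OAc and C13–OAc)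
Conditions: Ac2O, pyridine, DMAP (cat.), CH2Cl2, 0 °C
Reagents that add atoms: acetic anhydride, CC(=O)OC(C)=O
Why: Acetylation installs the C9 acetate of the target and turns C13–OH into the leaving group needed in step 15.

Step 13
Reactants: 23 the diacetate
Product: 24 primary alcohol (C6–OH)
Conditions: HF·pyridine, pyridine, THF, 0 °C
Reagents that add atoms: none
Why: Buffered fluoride desilylation removes the primary silyl ether without acid that would harm the enol ether.

Step 14
Reactants: 24 the primary alcohol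
Product: 25 C6 aldehyde
Conditions: Dess–Martin periodinane, NaHCO3, CH2Cl2, 0 °C
Reagents that add atoms: none
Why: Mild Dess–Martin oxidation to the aldehyde without epimerising C5.

Step 15
Reactants: 25 the C6 aldehyde
Product: 27 15-O-(4-methoxybenzyl) ether of the target, via seco hydroxy ester 26 (not isolated)
Conditions: SmI2 (2.5 equiv), THF, no proton donor, −78 to −20 °C; aq. NH4Cl
Reagents that add atoms: none
Why: Proposed new method: electron transfer from divalent samarium to the aldehyde gives a ketyl radical that adds 7-exo-trig to C7 of the enoate (the key C6–C7 bond); a second electron gives the samarium enolate, which expels the C13 acetate to form the exocyclic methylene, and the C6 samarium alkoxide lactonizes onto the methyl ester; the anti arrangement of ketyl oxygen and ester carbon in the chelated transition state should give the trans-lactone (C6, C7), and the extended C6···C9 tether imposed by the rigid oxabicycle is expected to put H8 beside the forming bond and the C8 acyloxy group outside, giving the cis H7/H8 relationship (a prediction from models, not precedent); closest known reaction types are samarium diiodide aldehyde–enoate ketyl–olefin cyclization with lactonization and β-elimination of samarium β-acyloxy enolates.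

Step 16
Reactants: 27 the 15-O-(4-methoxybenzyl) ether
Product: 28 target CNP0013863.3
Conditions: DDQ, CH2Cl2–pH 7 buffer (10:1), 0 °C
Reagents that add atoms: none
Why: Oxidative cleavage of the p-methoxybenzyl ether with DDQ under buffered conditions frees C15–OH and leaves esters, lactone and enol ether untouched.

**Compound list**

1 | 3-methoxycyclopent-2-en-1-one | COC1=CC(=O)CC1 | starting material
2 | allylmagnesium bromide | C=CC[Mg]Br | starting material
3 | 3-(prop-2-en-1-yl)cyclopent-2-en-1-one | C=CCC1=CC(=O)CC1 | intermediate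
4 | (1S)-3-(prop-2-en-1-yl)cyclopent-2-en-1-ol | O[C@@H]1C=C(CC=C)CC1 | intermediate
5 | (bromomethyl)chlorodimethylsilane | C[Si](C)(Cl)CBr | starting material
6 | (bromomethyl)dimethylsilyl ether of 4 | C[Si](C)(CBr)O[C@@H]1C=C(CC=C)CC1 | intermediate
7 | cis-fused 3,3-dimethyl-2-oxa-3-silabicyclo[3.3.0]octane with allyl cis to the siloxane ring | C[Si]1(C)C[C@@H]2[C@H](CC=C)CC[C@@H]2O1 | intermediate
8 | (1S,2S,3S)-2-(hydroxymethyl)-3-(prop-2-en-1-yl)cyclopentan-1-ol | O[C@@H]1[C@H](CO)[C@H](CC=C)CC1 | intermediate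
9 | (1S,2S,3S)-2-[(tert-butyldimethylsilyloxy)methyl]-3-(prop-2-en-1-yl)cyclopentan-1-ol | O[C@@H]1[C@H](CO[Si](C)(C)C(C)(C)C)[C@H](CC=C)CC1 | intermediate
10 | (2S,3S)-2-[(tert-butyldimethylsilyloxy)methyl]-3-(prop-2-en-1-yl)cyclopentan-1-one | O=C1[C@H](CO[Si](C)(C)C(C)(C)C)[C@H](CC=C)CC1 | intermediate
11 | (1S,2S,3S)-1-[(4-methoxybenzyloxy)methyl]-2-[(tert-butyldimethylsilyloxy)methyl]-3-(prop-2-en-1-yl)cyclopentan-1-ol | O[C@]1(COCc2ccc(OC)cc2)[C@H](CO[Si](C)(C)C(C)(C)C)[C@H](CC=C)CC1 | intermediate
12 | cyclopentylacetaldehyde from 11 (open form of the bridged lactol) | O[C@]1(COCc2ccc(OC)cc2)[C@H](CO[Si](C)(C)C(C)(C)C)[C@H](CC=O)CC1 | intermediate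
13 | (E)-2-substituted 3-(dimethylamino)acrolein (enaminal) from 12 | O[C@]1(COCc2ccc(OC)cc2)[C@H](CO[Si](C)(C)C(C)(C)C)[C@H](/C(C=O)=C\N(C)C)CC1 | intermediate
14 | 1-[(4-methoxybenzyloxy)methyl]-8-[(tert-butyldimethylsilyloxy)methyl]-2-oxabicyclo[3.2.1]oct-3-ene-4-carbaldehyde | O=CC1=CO[C@@]2(COCc3ccc(OC)cc3)CC[C@@H]1[C@H]2CO[Si](C)(C)C(C)(C)C | intermediate
15 | (R)-2-methylbutanoic acid | CC[C@@H](C)C(O)=O | starting material
16 | acrolein | C=CC=O | starting material
17 | (R)-2-methylbutanoyl chloride | CC[C@@H](C)C(Cl)=O | intermediate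
18 | 3-chloroprop-1-en-1-yl (R)-2-methylbutanoate (E shown; E/Z mixture used) | CC[C@@H](C)C(=O)O/C=C/CCl | intermediate
19 | trimethylsilyl ether of 20 | C=C[C@H](OC(=O)[C@H](C)CC)[C@@H](O[Si](C)(C)C)C1=CO[C@@]2(COCc3ccc(OC)cc3)CC[C@@H]1[C@H]2CO[Si](C)(C)C(C)(C)C | intermediate
20 | syn adduct: C9–OH, C8–O-(R)-2-methylbutanoyl, C7 vinyl | C=C[C@H](OC(=O)[C@H](C)CC)[C@@H](O)C1=CO[C@@]2(COCc3ccc(OC)cc3)CC[C@@H]1[C@H]2CO[Si](C)(C)C(C)(C)C | intermediate
21 | methyl 2-(hydroxymethyl)acrylate | C=C(CO)C(=O)OC | starting material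
22 | (E)-enoate diol (C13–OH, C9–OH) | COC(=O)/C(CO)=C/[C@H](OC(=O)[C@H](C)CC)[C@@H](O)C1=CO[C@@]2(COCc3ccc(OC)cc3)CC[C@@H]1[C@H]2CO[Si](C)(C)C(C)(C)C | intermediate
23 | diacetate (C13–OAc, C9–OAc) | COC(=O)/C(COC(C)=O)=C/[C@H](OC(=O)[C@H](C)CC)[C@@H](OC(C)=O)C1=CO[C@@]2(COCc3ccc(OC)cc3)CC[C@@H]1[C@H]2CO[Si](C)(C)C(C)(C)C | intermediate
24 | C6 primary alcohol | COC(=O)/C(COC(C)=O)=C/[C@H](OC(=O)[C@H](C)CC)[C@@H](OC(C)=O)C1=CO[C@@]2(COCc3ccc(OC)cc3)CC[C@@H]1[C@H]2CO | intermediate
25 | C6 aldehyde | COC(=O)/C(COC(C)=O)=C/[C@H](OC(=O)[C@H](C)CC)[C@@H](OC(C)=O)C1=CO[C@@]2(COCc3ccc(OC)cc3)CC[C@@H]1[C@H]2C=O | intermediate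
26 | seco hydroxy ester (cyclized, C6–OH, α-methylene methyl ester) | C=C(C(=O)OC)[C@@H]1[C@H](OC(=O)[C@H](C)CC)[C@@H](OC(C)=O)C2=CO[C@@]3(COCc4ccc(OC)cc4)CC[C@@H]2[C@H]3[C@H]1O | intermediate
27 | 15-O-(4-methoxybenzyl) ether of the target | C=C1C(=O)O[C@H]2[C@H]1[C@H](OC(=O)[C@H](C)CC)[C@@H](OC(C)=O)C1=CO[C@@]3(COCc4ccc(OC)cc4)CC[C@@H]1[C@@H]23 | intermediate
28 | CNP0013863.3 | C=C1C(=O)O[C@H]2[C@H]1[C@H](OC(=O)[C@H](C)CC)[C@@H](OC(C)=O)C1=CO[C@@]3(CO)CC[C@@H]1[C@@H]23 | target

**Step count and risks**

Total step count: 16. Longest linear sequence: 15 (steps 1–8 and 10–16; step 9 is the one-step side branch).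

Steps most likely to fail, in route order:

Step 10 (acyloxyallylation). The enal is a deactivated vinylogous formate, and catalyst control with a new, chiral acyloxy group is untested. Fallback, reagent-controlled and stepwise: it sets out from 14 and returns at 23. Brown allylboration of 14 with the (Z)-γ-(methoxymethoxy)allyl-diisopinocampheylborane (from allyl methoxymethyl ether, s-BuLi, Ipc2BOMe, BF3·OEt2; oxidative work-up) gives the syn methoxymethyl ether alcohol F1. Acetylation (Ac2O, pyridine) gives the C9 acetate F2. Me2BBr at −78 °C removes the methoxymethyl group to give the C8 alcohol F3. Steglich esterification with 15 (DCC, DMAP) gives the vinyl diester F4. Cross metathesis of F4 with 21 gives the hydroxy enoate F5, and acetylation of F5 gives 23.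

Step 11 (cross metathesis). An allylic-ester alkene and a 1,1-disubstituted acrylate are both slow partners. Fallback, intramolecular instead of intermolecular: it sets out from 20 and returns at 22. Silylation of 20 with Ph2SiCl2 and imidazole, then addition of 21, gives the mixed diphenylsilaketal F6. Ring-closing metathesis (second-generation Grubbs catalyst, toluene, 80 °C) gives the eight-membered cyclic silaketal F7 with the same alkene geometry. NH4F in MeOH at 0 °C cleaves the tether to give 22.

Step 15 (key reductive cyclization). Direct reduction of the doubly allylic enoate may compete with ketyl formation. The C7 face selectivity rests on a model, and excess SmI2 could reduce the α-methylene lactone. Fallback, polar instead of radical: it sets out from 25 and returns at 27 with no new isolated compound. Pd(PPh3)4 (5 mol%) and InI in THF convert the primary allylic acetate into an allylindium species (umpolung of the π-allylpalladium). This adds through C7 to the aldehyde in a closed six-membered transition state, and the resulting alkoxide lactonizes to 27.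

Further compounds
F1 | step 10 | syn adduct with C9–OH and C8–O-methoxymethyl | C=C[C@H](OCOC)[C@@H](O)C1=CO[C@@]2(COCc3ccc(OC)cc3)CC[C@@H]1[C@H]2CO[Si](C)(C)C(C)(C)C
F2 | step 10 | C9 acetate of F1 | C=C[C@H](OCOC)[C@@H](OC(C)=O)C1=CO[C@@]2(COCc3ccc(OC)cc3)CC[C@@H]1[C@H]2CO[Si](C)(C)C(C)(C)C
F3 | step 10 | C8 alcohol, C9 acetate | C=C[C@H](O)[C@@H](OC(C)=O)C1=CO[C@@]2(COCc3ccc(OC)cc3)CC[C@@H]1[C@H]2CO[Si](C)(C)C(C)(C)C
F4 | step 10 | C8 (R)-2-methylbutanoate, C9 acetate, C7 vinyl | C=C[C@H](OC(=O)[C@H](C)CC)[C@@H](OC(C)=O)C1=CO[C@@]2(COCc3ccc(OC)cc3)CC[C@@H]1[C@H]2CO[Si](C)(C)C(C)(C)C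
F5 | step 10 | (E)-enoate with C13–OH and C9–OAc | COC(=O)/C(CO)=C/[C@H](OC(=O)[C@H](C)CC)[C@@H](OC(C)=O)C1=CO[C@@]2(COCc3ccc(OC)cc3)CC[C@@H]1[C@H]2CO[Si](C)(C)C(C)(C)C
F6 | step 11 | mixed diphenylsilaketal of 20 and 21 | C=C[C@H](OC(=O)[C@H](C)CC)[C@@H](O[Si](OCC(=C)C(=O)OC)(c1ccccc1)c1ccccc1)C1=CO[C@@]2(COCc3ccc(OC)cc3)CC[C@@H]1[C@H]2CO[Si](C)(C)C(C)(C)C
F7 | step 11 | eight-membered cyclic diphenylsilaketal (ring-closed F6) | COC(=O)C1=C[C@H](OC(=O)[C@H](C)CC)[C@@H](O[Si](c2ccccc2)(c2ccccc2)OC1)C2=CO[C@@]3(COCc4ccc(OC)cc4)CC[C@@H]2[C@H]3CO[Si](C)(C)C(C)(C)C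
F0 | step 15 | none | none
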